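If each partner turns one substrate into product and each protic impurity spoils one partner, I judge a flask by its reach, the part of the two substrates charged that the partner can serve once the impurity has taken its own charge 45.0%.

all flasks: free catalyst 16 mM; added ligand 19 mM

| flask | left-handed substrate | right-handed substrate | partner | protic impurity | remark | time |
|---|---|---|---|---|---|---|
| north | 1.6 M | 1.6 M | 0.96 M | 0.24 M | run made earlier |  |
| flask | 0.80 M | 0.80 M | 0.960 M | 0.240 M |  | 2.0 d |
north run (percent of the left-handed substrate and right-handed substrate together charged)

| time / h | left-handed substrate / % | right-handed substrate / % |
|---|---|---|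
| 1.00 | 48.0 | 50.0 |
| 3.00 | 43.5 | 50.1 |
| 5.00 | 41.6 | 49.6 |
| 8.00 | 37.1 | 49.2 |
| 12.0 | 34.6 | 48.7 |
| 15.0 | 32.6 | 48.8 |

(standard deviation of a reading: 0.5 percentage points)
1. part of the left-handed substrate and right-handed substrate charged together that has reacted at 2.0 d
2. excess of left-handed product over right-handed product in the product at 2.0 d
3. excess of right-handed substrate over left-handed substrate among what is left of the two at 2.0 d
- free catalyst is single-handed; left-handed substrate and right-handed substrate are mirror images of each other, charged as a racemate, each of them at the stated concentration
- the numbers in the tables scatter by 0.5 percentage points (one standard deviation)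
- steps under discussion: partner + catalyst intermediate A -> free catalyst + left-handed product; free catalyst + right-handed substrate <-> catalyst intermediate B; partner + protic impurity -> quenched reagent; left-handed product <-> right-handed product; partner + catalyst intermediate B -> free catalyst + right-handed product; free catalyst + added ligand <-> idle complex; free catalyst + left-handed substrate <-> catalyst intermediate A
- an excess is the difference of the two amounts in percent of their sum
- an excess is below zero if the other one leads

In the flask, partner is the limiting reagent. The north run has the same partner over twice the substrate, so its reach is 22.5%. I work with the fraction of that reach still open: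

| north, time | part reacted | fraction of reach left |
|---|---|---|
| 3.00 h | 6.40% | 0.716 |
| 8.00 h | 13.7% | 0.391 |
| 15.0 h | 18.6% | 0.173 |

Reading down the last column, the first span gives a decay rate of 0.121 h⁻¹ and the second 0.116 h⁻¹. Within the scatter these are one rate, so the north run looks pseudo-first-order, and I read 0.118 h⁻¹ across both spans.

The flask has half the left-handed substrate. I assume the rate falls with it, so I halve that rate. Over 2.0 d I expect 42.4% reacted. This reckoning gives no excess.

The forecast, above me on the reacted part, says 43.5%, 80% and 61.5%, holding that “partner is the limiting reagent”.

The flask gives 40.1%, 62.2% and 60.9%.

    partner + catalyst intermediate A → free catalyst + left-handed product (k = 13.0 M⁻¹ h⁻¹)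
    free catalyst + right-handed substrate ⇌ catalyst intermediate B (K = 0.320 M⁻¹, k = 800 M⁻¹ h⁻¹)
    partner + protic impurity → quenched reagent (k = 0.350 M⁻¹ h⁻¹)
    left-handed product ⇌ right-handed product (k = 0.00560 h⁻¹)
    partner + catalyst intermediate B → free catalyst + right-handed product (k = 2.60 M⁻¹ h⁻¹)
    free catalyst + added ligand ⇌ idle complex, settled at all times (K = 260 M⁻¹)
    free catalyst + left-handed substrate ⇌ catalyst intermediate A (K = 3.70 M⁻¹, k = 44.0 M⁻¹ h⁻¹)

At 2.00 d the flask stands at 89.1% of its reach, with 8.7% of the partner still there unbound. The reach gives no excess, but two steps acting together are part of the reason for the lead of left-handed product in the flask: free catalyst + left-handed substrate into catalyst intermediate A, both ways, and the return of catalyst intermediate B to free catalyst + right-handed substrate. Taking away the first turns 62.2% into −76.1%, and taking away the second turns it into −66.4%.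

A neighbour flask with less added ligand, 0.0076 M, keeps the reach of 45.0%. Taking off its unbound partner (3.5% left) and adding back its unspent impurity (3.3% left) gives 43.4%, and the computed result is 43.7%.

Readings and results are simulated for an exercise; noise was put on by code.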